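The C8–C9 bond of the oxirane is also a bond of the seven-membered ring B and is flanked by two methylene groups (C7, C10), so the epoxide is read as a trisubstituted cycloheptene. The key step, ring-closing olefin metathesis, joins an allyl arm on the quaternary C1 and a methallyl arm on the carbinol C6 of a fully substituted cyclopentane (ring A) and closes ring B as the C8=C9 alkene; the homoallylic C6–OH then directs epoxidation. The precursor is a monocyclic diene that already carries the C4 aryl ester and the stereocentres C1, C4, C5 and C6, built from (S)-terpinen-4-ol by ring contraction, allylboration, anionic oxy-Cope shift and chelation-controlled methallylation.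

Key step: step 9

Remarks on the chemistry:
- Locants in the text follow daucane numbering: C1 = methyl-bearing ring-fusion carbon, C2, C3, C4 = carbon bearing isopropyl and the ester oxygen, C5 = ring-fusion CH, C6 = carbinol carbon, C7, C8 = methyl-bearing oxirane carbon, C9 = oxirane CH, C10, C15 = methyl on C1. Ring A = C1–C5; ring B = C1, C5–C10. The β face is that of the C15 methyl, the α face that of H-5. Systematic names of monocyclic compounds keep their own locants.
- Assumption: (S)-(+)-terpinen-4-ol is used as enantiopure commercial material.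

Step 1
Reactants: 1 (S)-(+)-terpinen-4-ol; 2 triethylsilyl trifluoromethanesulfonate
Product: 3 (S)-triethyl{[4-methyl-1-(propan-2-yl)cyclohex-3-en-1-yl]oxy}silane
Conditions: 2,6-lutidine, CH2Cl2, 0 °C
Reagents that add atoms: triethylsilyl trifluoromethanesulfonate CC[Si](CC)(CC)OS(=O)(=O)C(F)(F)F
Why: Silyl triflate O-silylation should work even on this hindered tertiary alcohol and masks the oxygen so that it cannot be lost by retro-aldol cleavage or acid-assisted β-elimination in steps 2 and 3; the C4 stereocentre comes from the chiral pool and is not touched.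

Step 2
Reactants: 3 silyl ether; 4 ozone
Product: 6 (S)-3-isopropyl-6-oxo-3-(triethylsilyloxy)heptanal, via secondary ozonide 5 (not isolated)
Conditions: O3, CH2Cl2, −78 °C; then PPh3, −78 to 23 °C
Reagents that add atoms: ozone [O-][O+]=O
Why: Ozonolysis with reductive work-up cleaves the only C=C bond and gives an open-chain 1,6-keto aldehyde whose aldehyde carbon is the future C6 and whose methyl ketone carbon is the future C1.

Step 3
Reactants: 6 keto aldehyde
Product: 8 (R)-5-hydroxy-5-isopropyl-2-methylcyclopent-1-ene-1-carbaldehyde, via silyl ether enal 7 (not isolated)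
Conditions: Bn2NH·CF3CO2H, toluene, 50 °C; then aq HF, MeCN, 0 °C
Reagents that add atoms: none
Why: Amine-catalysed intramolecular aldol condensation, in which the aldehyde enamine adds 5-exo-trig to the methyl ketone and the new tertiary OH is lost by acid-assisted dehydration to the conjugated enal (ring contraction to ring A), while the non-basic silyl ether should survive until fluoride removes it; C4 is not involved.

Step 4
Reactants: 8 hydroxy enal; 9 (−)-B-allyldiisopinocampheylborane
Product: 11 (R)-2-[(S)-1-hydroxybut-3-en-1-yl]-1-isopropyl-3-methylcyclopent-2-en-1-ol, via borinate ester 10 (not isolated)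
Conditions: 9 (1.5 equiv), Et2O, −78 °C; then NaOH, H2O2, 0 to 23 °C
Reagents that add atoms: (−)-B-allyldiisopinocampheylborane C=CCB([C@@H]1C[C@@H]2C[C@H]([C@H]1C)C2(C)C)[C@@H]1C[C@@H]2C[C@H]([C@H]1C)C2(C)C
Why: Brown allylboration through a closed chair transition state, in which the reagent derived from (+)-α-pinene should set the (S)-carbinol at C6 under reagent control, as it does for other aldehydes whose substituent outranks allyl; C4 lies 1,3 to the carbonyl carbon and is expected to exert little opposing bias.

Step 5
Reactants: 11 bis-allylic diol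
Product: 15 (1R,2R,5R)-2-allyl-5-hydroxy-5-isopropyl-2-methylcyclopentane-1-carbaldehyde, via dipotassium dialkoxide 12 (not isolated), via dipotassium enolate 13 (not isolated), via epimeric aldehyde mixture 14 (not isolated)
Conditions: KH (2.3 equiv), THF, 0 to 45 °C; aq NH4Cl, −40 °C; then Et3N (0.2 equiv), CH2Cl2, 23 °C
Reagents that add atoms: none
Why: Anionic oxy-Cope rearrangement moves the allyl group from C6 to C1 through a chair transition state in which allylic 1,3-strain keeps the carbinol H eclipsed with the C15 methyl and K+ bridges the two alkoxides, so the (S)-carbinol should deliver allyl to the α face of C1 (cis to isopropyl) by 1,3-chirality transfer and set the quaternary centre; the dianion cannot undergo β-elimination, and after protonation Et3N equilibrates C5 to the epimer with the formyl group trans to isopropyl and allyl and hydrogen-bonded to C4–OH.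

Step 6
Reactants: 15 hydroxy aldehyde; 16 2-methylallylmagnesium chloride
Product: 18 (S)-1-[(1S,2R,5R)-2-allyl-5-hydroxy-5-isopropyl-2-methylcyclopentyl]-3-methylbut-3-en-1-ol, via chloromagnesium alkoxide 17 (not isolated)
Conditions: 16 (2.5 equiv), THF, −78 °C; aq NH4Cl
Reagents that add atoms: 2-methylallylmagnesium chloride CC(=C)C[Mg]Cl
Why: Chelation-controlled Grignard addition, in which the first equivalent forms the C4 magnesium alkoxide that binds the aldehyde oxygen in a six-membered chelate cis-fused to ring A and the second equivalent attacks the exposed exo face of the carbonyl, which should give the 1,3-anti diol with (S)-C6.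

Step 7
Reactants: 18 diol; 19 tert-butyldimethylsilyl trifluoromethanesulfonate
Product: 20 (1R,2S,3R)-3-allyl-2-[(S)-1-(tert-butyldimethylsilyloxy)-3-methylbut-3-en-1-yl]-1-isopropyl-3-methylcyclopentan-1-ol
Conditions: 19 (1.1 equiv), 2,6-lutidine, CH2Cl2, −78 °C
Reagents that add atoms: tert-butyldimethylsilyl trifluoromethanesulfonate CC(C)(C)[Si](C)(C)OS(=O)(=O)C(F)(F)F
Why: Silylation is governed by steric hindrance, so the secondary C6–OH should react and the tertiary C4–OH, flanked by isopropyl and C5, should not, which differentiates the diol for the acylation; no stereocentre is affected.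

Step 8
Reactants: 20 silyl ether; 21 4-(benzyloxy)benzoyl chloride
Product: 24 (1R,2S,3R)-3-allyl-2-[(S)-1-hydroxy-3-methylbut-3-en-1-yl]-1-isopropyl-3-methylcyclopentyl 4-(benzyloxy)benzoate, via lithium alkoxide 22 (not isolated), via silyl ether ester 23 (not isolated)
Conditions: n-BuLi, THF, −78 °C; 21, −78 to 23 °C; then HF·pyridine, THF, 0 to 23 °C
Reagents that add atoms: 4-(benzyloxy)benzoyl chloride O=C(Cl)c1ccc(OCc2ccccc2)cc1
Why: Acyl transfer from an aroyl chloride to a lithium tertiary alkoxide installs the hindered ester while O6 is masked, and acidic fluoride then removes the silyl group without forming a C6 alkoxide that could start a 1,3-acyl shift.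

Step 9
Reactants: 24 hydroxy ester diene
Product: 25 (1R,4R,5S,6S)-6-hydroxydauc-8-en-4-yl 4-(benzyloxy)benzoate (trans-fused rings A and B, C8=C9 alkene with CH3 on C8, 1β-CH3, 4α-isopropyl, 4β-aroyloxy, 5α-H, 6α-OH)
Conditions: second-generation Grubbs catalyst (H2IMes)(PCy3)Cl2Ru=CHPh (5 mol %), CH2Cl2 (5 mM), 40 °C
Reagents that add atoms: none
Why: The ruthenium benzylidene first exchanges with the monosubstituted alkene of the C1 allyl arm; the new alkylidene at C9 adds [2+2] to the 1,1-disubstituted alkene of the methallyl arm, and cycloreversion of the metallacyclobutane releases ethene and creates the C8=C9 double bond. The closest known reaction type is ring-closing olefin metathesis to trisubstituted cycloheptenes fused to cyclopentanes in hydroazulene terpenoid synthesis. Ring B is closed as a seven-membered carbocycle by this one bond between arms held on the adjacent ring-A carbons C1 and C5, and the ring size enforces the Z alkene. No stereocentre is created, and C1, C4, C5 and C6 are untouched under the neutral conditions. The step needs ring closure to beat intermolecular metathesis; high dilution, the slow homodimerisation of the 1,1-disubstituted and the neopentyl-type alkene, and loss of volatile ethene should secure this. The free C6–OH and the aryl ester are functional groups that this catalyst tolerates.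

Step 10
Reactants: 25 homoallylic alcohol; 26 tert-butyl hydroperoxide
Product: 27 (1R,4R,5S,6S,8R,9S)-8,9-epoxy-6-hydroxydaucan-4-yl 4-(benzyloxy)benzoate (8α,9α-epoxide)
Conditions: VO(acac)2 (5 mol %), t-BuOOH, CH2Cl2, 0 to 23 °C
Reagents that add atoms: tert-butyl hydroperoxide CC(C)(C)OO
Why: Hydroxyl-directed vanadium-catalysed epoxidation of a homoallylic alcohol, in which the vanadium alkoxide of the α-oriented C6–OH delivers oxygen to the α face of C8=C9, the face also left open by the β C15 methyl, which should set C8 (R) and C9 (S) syn to the hydroxyl.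

Step 11
Reactants: 27 benzyl ether
Product: 28 (1R,4R,5S,6S,8R,9S)-8,9-epoxy-6-hydroxydaucan-4-yl 4-hydroxybenzoate (target)
Conditions: H2 (1 atm), Pd/C, EtOAc, 23 °C
Reagents that add atoms: none
Why: Hydrogenolysis of the aryl benzyl ether under neutral conditions frees the phenol; the unactivated trisubstituted epoxide, the tertiary ester and all stereocentres should survive, and no base is present to move the acyl group to O6.

Compound list
1 | (S)-(+)-terpinen-4-ol, (S)-4-methyl-1-(propan-2-yl)cyclohex-3-en-1-ol | CC(C)[C@]1(O)CCC(C)=CC1 | starting material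
2 | triethylsilyl trifluoromethanesulfonate | CC[Si](CC)(CC)OS(=O)(=O)C(F)(F)F | starting material
3 | (S)-triethyl{[4-methyl-1-(propan-2-yl)cyclohex-3-en-1-yl]oxy}silane | CC(C)[C@]1(O[Si](CC)(CC)CC)CCC(C)=CC1 | intermediate
4 | ozone | [O-][O+]=O | starting material
5 | secondary ozonide of 3 (1,2,4-trioxolane across the former C=C, mixture at the two acetal carbons) | CC(C)[C@]1(O[Si](CC)(CC)CC)CCC2(C)OOC(C1)O2 | intermediate
6 | (S)-3-isopropyl-6-oxo-3-(triethylsilyloxy)heptanal | CC(C)[C@](CC=O)(O[Si](CC)(CC)CC)CCC(C)=O | intermediate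
7 | (R)-5-isopropyl-2-methyl-5-(triethylsilyloxy)cyclopent-1-ene-1-carbaldehyde | CC(C)[C@]1(O[Si](CC)(CC)CC)CCC(C)=C1C=O | intermediate
8 | (R)-5-hydroxy-5-isopropyl-2-methylcyclopent-1-ene-1-carbaldehyde | CC(C)[C@]1(O)CCC(C)=C1C=O | intermediate
9 | (−)-B-allyldiisopinocampheylborane | C=CCB([C@@H]1C[C@@H]2C[C@H]([C@H]1C)C2(C)C)[C@@H]1C[C@@H]2C[C@H]([C@H]1C)C2(C)C | starting material
10 | diisopinocampheylborinate of 11 at the secondary oxygen | CC(C)[C@]1(O)CCC(C)=C1[C@H](CC=C)OB([C@@H]1C[C@@H]2C[C@H]([C@H]1C)C2(C)C)[C@@H]1C[C@@H]2C[C@H]([C@H]1C)C2(C)C | intermediate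
11 | (R)-2-[(S)-1-hydroxybut-3-en-1-yl]-1-isopropyl-3-methylcyclopent-2-en-1-ol | CC(C)[C@]1(O)CCC(C)=C1[C@@H](O)CC=C | intermediate
12 | dipotassium dialkoxide of 11 | [K+].[K+].CC(C)[C@]1([O-])CCC(C)=C1[C@@H]([O-])CC=C | intermediate
13 | dipotassium salt of the (Z)-enolate and C4 alkoxide of 15 | [K+].[K+].CC(C)[C@]1([O-])CC[C@](C)(CC=C)/C1=C/[O-] | intermediate
14 | (2R,5R)-2-allyl-5-hydroxy-5-isopropyl-2-methylcyclopentane-1-carbaldehyde (both epimers at the formyl-bearing carbon) | CC(C)[C@]1(O)CC[C@](C)(CC=C)C1C=O | intermediate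
15 | (1R,2R,5R)-2-allyl-5-hydroxy-5-isopropyl-2-methylcyclopentane-1-carbaldehyde | CC(C)[C@]1(O)CC[C@](C)(CC=C)[C@H]1C=O | intermediate
16 | 2-methylallylmagnesium chloride | CC(=C)C[Mg]Cl | starting material
17 | chloromagnesium alkoxide of 15 | CC(C)[C@]1(O[Mg]Cl)CC[C@](C)(CC=C)[C@H]1C=O | intermediate
18 | (S)-1-[(1S,2R,5R)-2-allyl-5-hydroxy-5-isopropyl-2-methylcyclopentyl]-3-methylbut-3-en-1-ol | CC(C)[C@]1(O)CC[C@](C)(CC=C)[C@H]1[C@@H](O)CC(C)=C | intermediate
19 | tert-butyldimethylsilyl trifluoromethanesulfonate | CC(C)(C)[Si](C)(C)OS(=O)(=O)C(F)(F)F | starting material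
20 | (1R,2S,3R)-3-allyl-2-[(S)-1-(tert-butyldimethylsilyloxy)-3-methylbut-3-en-1-yl]-1-isopropyl-3-methylcyclopentan-1-ol | CC(C)[C@]1(O)CC[C@](C)(CC=C)[C@H]1[C@@H](O[Si](C)(C)C(C)(C)C)CC(C)=C | intermediate
21 | 4-(benzyloxy)benzoyl chloride | O=C(Cl)c1ccc(OCc2ccccc2)cc1 | starting material
22 | lithium alkoxide of 20 | [Li+].CC(C)[C@]1([O-])CC[C@](C)(CC=C)[C@H]1[C@@H](O[Si](C)(C)C(C)(C)C)CC(C)=C | intermediate
23 | (1R,2S,3R)-3-allyl-2-[(S)-1-(tert-butyldimethylsilyloxy)-3-methylbut-3-en-1-yl]-1-isopropyl-3-methylcyclopentyl 4-(benzyloxy)benzoate | CC(C)[C@]1(OC(=O)c2ccc(OCc3ccccc3)cc2)CC[C@](C)(CC=C)[C@H]1[C@@H](O[Si](C)(C)C(C)(C)C)CC(C)=C | intermediate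
24 | (1R,2S,3R)-3-allyl-2-[(S)-1-hydroxy-3-methylbut-3-en-1-yl]-1-isopropyl-3-methylcyclopentyl 4-(benzyloxy)benzoate | CC(C)[C@]1(OC(=O)c2ccc(OCc3ccccc3)cc2)CC[C@](C)(CC=C)[C@H]1[C@@H](O)CC(C)=C | intermediate
25 | (1R,4R,5S,6S)-6-hydroxydauc-8-en-4-yl 4-(benzyloxy)benzoate | CC(C)[C@]1(OC(=O)c2ccc(OCc3ccccc3)cc2)CC[C@]2(C)CC=C(C)C[C@H](O)[C@H]21 | intermediate
26 | tert-butyl hydroperoxide | CC(C)(C)OO | starting material
27 | (1R,4R,5S,6S,8R,9S)-8,9-epoxy-6-hydroxydaucan-4-yl 4-(benzyloxy)benzoate | CC(C)[C@]1(OC(=O)c2ccc(OCc3ccccc3)cc2)CC[C@]2(C)C[C@@H]3O[C@]3(C)C[C@H](O)[C@H]21 | intermediate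
28 | (1R,4R,5S,6S,8R,9S)-8,9-epoxy-6-hydroxydaucan-4-yl 4-hydroxybenzoate | CC(C)[C@]1(OC(=O)c2ccc(O)cc2)CC[C@]2(C)C[C@@H]3O[C@]3(C)C[C@H](O)[C@H]21 | target

Total step count: 11. Longest linear sequence: 11 steps (from 1; the route is fully linear, and reactants 2, 4, 9, 16, 19, 21 and 26 are purchased).

Steps most likely to fail

1. Step 5 (anionic oxy-Cope shift). What may go wrong: allyl transfer to the β face of C1 if the chair with the carbinol oxygen turned towards the C15 methyl competes, or cleavage of the bis-allylic alkoxide (loss of the allyl group) instead of the [3,3] shift.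

2. Step 3 (aldol condensation). What may go wrong: β-elimination of the C4 silyloxy group from the enamine, or slow bond formation at the neopentyl α-carbon so that the ketone enolises and condenses in the other sense. The fallback sets out from 6 and comes back at 7 (then 8 as in step 3). The aldehyde, which enolises before the ketone, is converted with Me3SiOTf and Et3N (−78 °C) into the trimethylsilyl enol ether F1. TiCl4 (CH2Cl2, −78 °C) effects an intramolecular Mukaiyama aldol addition to the ketone and gives the β-hydroxy aldehyde F2 without any enamine. The Burgess reagent then dehydrates the free tertiary alcohol to enal 7.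

3. Step 8 (acylation of the tertiary alcohol). What may go wrong: incomplete acyl transfer to the very hindered C4 alkoxide, or migration of the silyl group from O6 to O4 followed by acylation at O6. The fallback sets out from 18 and comes back at 24. Diol 18 and 4-(benzyloxy)benzaldehyde (PPTS, MgSO4, CH2Cl2) give the cyclic acetal F3. DDQ in wet CH2Cl2 abstracts the acetal hydrogen and water adds to the dioxacarbenium ion. The ortho acid should collapse with release of the less hindered, more acidic secondary O6–H, which leaves the aroyl group on O4 and gives 24 without any strong base.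

Further compounds
F1 | step 3 | (R)-5-isopropyl-5-(triethylsilyloxy)-7-(trimethylsilyloxy)hept-6-en-2-one (E/Z mixture) | CC(C)[C@](C=CO[Si](C)(C)C)(O[Si](CC)(CC)CC)CCC(C)=O
F2 | step 3 | (5R)-2-hydroxy-5-isopropyl-2-methyl-5-(triethylsilyloxy)cyclopentane-1-carbaldehyde (mixture at C1 and C2) | CC(C)[C@]1(O[Si](CC)(CC)CC)CCC(C)(O)C1C=O
F3 | step 8 | O4,O6-[4-(benzyloxy)benzylidene] acetal of 18 (1,3-dioxane, both epimers at the acetal carbon) | CC(C)[C@]12CC[C@](C)(CC=C)[C@H]1[C@H](CC(C)=C)OC(c1ccc(OCc3ccccc3)cc1)O2
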